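## Analysis of the target

Locants used in this text only: hydroazulene C1–C10 (C1 alkene carbon with methyl, C2 alkene CH, C3 CH2, C4 and C5 ring-fusion CH, C6 and C7 CH2 of ring D, C8 carbinol of ring D, C9 CMe2, C10 linker-bearing CH of ring C); linker C12 (on C10) and C11 (on C13); ring B C13 (linker-bearing CH), C14 (quaternary, methyl), C19 (CH–O), C20, C21, C22 (carbinol); ring A C14, C15, C16, C17 (C=O), C18 (CMe2), O, C19.

The target joins two bicycles through the C11–C12 ethylene linker: a 2,2-dimethyloxepan-3-one (ring A) fused to a cyclohexane (ring B), and a cis-fused hydroazulene made of a cycloheptene (ring C) and a cyclopentane (ring D). It has eight stereocenters, four contiguous on ring B (C13, C14, C19, C22) and four on the hydroazulene (C4, C5, C8, C10); the linker separates the two sets, so neither can steer the other. On ring B the C13 side chain, the C14 methyl and the C22 hydroxyl share one face, and the ring A atoms on C14 (C15) and on C19 (O) the other, so ring A is cis-fused. On the hydroazulene H4, H5, H10 and the C8 hydroxyl share one face, the C8 methyl and the linker the other. Sensitive groups are the two tertiary alcohols (elimination under acid), the C1=C2 alkene (it can slip to the tetrasubstituted C1=C10 position) and the α-alkoxy ketone, which is therefore unveiled last. The hard points are the quaternary C14 bonded to C13, itself flanked by the fully substituted C22; the stereocenter C10 next to CMe2; two seven-membered rings; and the union of two enantiopure halves through a bare CH2–CH2. The strategy rests on one feature: ring B with C22 and its methyl, C21, C20, C19, C14 with both its carbon substituents (methyl and C15) and C13 is the carbon chain of linalool without its terminal CH2, closed by the single bond C13–C14. An acryloyl unit supplies C11 and C12.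

## Retrosynthetic reasoning

Target 45 to tris-silyl ether 43. The ketone is taken back to the secondary alcohol of triol 44, and the three hydroxyls to the silyl ethers of 43. This keeps the ketone and the two tertiary alcohols out of every organometallic and acidic step; the forward steps are a fluoride desilylation and an oxidation that only the secondary alcohol can undergo.

Tris-silyl ether 43 to enone 36 and iodide 19. The bond C10–C12 is cut. Both halves then carry all their other stereocenters, and the bond is made at a ketone carbon, which tolerates the neighbouring CMe2 better than any substitution would. Forward, alkyllithium 37 (from 19) adds to the C10 carbonyl of 36 to give 38, and an oxidative 1,3-shift moves the oxygen to C2 (39). A reagent-controlled reduction then sets the C2 carbinol (40), and a reductive allylic transposition through 41 and 42 delivers hydrogen to C10 on a defined face while the alkene returns to C1=C2. C10 and the alkene position are thus set by one stereospecific event, not by protonation next to CMe2.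

Iodide 19 to lactone 15. The C12 iodide is taken back to the lactone carbonyl (16, 17, 18). The lactone is kept until here because it protects the C22 oxygen and the linker carboxyl at once.

Lactone 15 to diol lactone 8. Ring A is cut at O–C18 (7-endo opening of epoxide 14 by the C19 hydroxyl) and at C16–C17 (coupling of the borane 12 from alkene 10 with bromide 11). Alkene 10 comes from aldehyde 9 and this from 8. The O–C18 bond is chosen because C19 already carries its oxygen with the right configuration and C18 is the carbon best able to take an oxygen nucleophile in the endo mode. C17 becomes a ketone, so the epoxide configuration is irrelevant.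

Diol lactone 8 to epoxy butenolide 6 (key disconnection). The bond C13–C14 is cut. A radical at C14, made by reductive opening of the epoxide with a trivalent titanium reagent, adds to the β-carbon of the unsaturated lactone. A radical is chosen because a quaternary carbon has to be joined to a carbon next to the fully substituted C22. Two features of 6 are deliberate. First, the unsaturated ester is closed onto the C22 oxygen as a butenolide. An open-chain enoate can cyclize through two chairs that give opposite configurations at C13, and the chair that places the C22 oxygen anti to the forming bond leads to the wrong one. The lactone allows attack only on the face that carries the tether, so C13 is fixed. Second, the hydroxymethyl group is left free. A bulky ether on it would be pushed anti to the titanoxy group, which gives the trans A/B relationship. A free hydroxyl can bind the titanium on the C19 oxygen, which holds C15 gauche to that oxygen, as the cis-fused target needs.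

Epoxy butenolide 6 to (R)-linalool 1 and acryloyl chloride 2. Ring-closing metathesis of the acrylate and vinyl groups of 5 gives the butenolide. The epoxide of 5 comes from Sharpless epoxidation of allylic alcohol 4 (sets C19, and defines C14 until the radical is formed), and 4 from allylic oxidation of the (E)-methyl group of ester 3, made from 1 and 2. The ester is made first so that no free tertiary hydroxyl is ever present beside the epoxide, which would close a tetrahydrofuran. The terminal CH2 of 1 leaves as ethene; C11 and C12 come from 2.

Enone 36 to (S)-linalool 20. Ring C is cut at C1=C2 (ring-closing metathesis of dienone 35). The isopropenyl ketone of 35 comes from nitrile 31 and bromide 32 through 33 and 34; the allyl group of 31 from methylidene compound 28 by hydroboration to 30 and coupling with 29; and 28 from ketone 27 and ketol 26. The C5–C9 bond is cut back to epoxide 22 and isobutyronitrile 23 (through 24, giving 25). Epoxide 22 comes from cyclopentenol 21, the metathesis product of 20. C8 is thus taken from the chiral pool, C5 is set by anti opening of an epoxide placed by the C8 hydroxyl, and C4 by hydrogen delivery to the less hindered face.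

## Alternatives that were turned down

Alternative 1: The hydroazulene is cut at C4–C5 and C9–C10. Forward, irradiation of the enol acetate A1 adds the enol double bond across the tethered trisubstituted alkene (de Mayo reaction), and methanolysis of the cyclobutyl acetate triggers a retro-aldol that expands the cyclopentane to ring C, giving diketone A2. In its favour: both carbocycles and the bond to the CMe2 carbon arise in one operation from a flat, easily made precursor, and for rings C and D this is clearly shorter than the nine steps to 36. Against it for this target: the C10 ketone of A2 lies between CMe2 and a CH(CH3) carbon and must become a CH that carries the linker beside a C1=C2 alkene, and an olefination or addition with a large partner at such a ketone is doubtful. The C8 ketone must become a methyl carbinol whose hydroxyl is cis to the ring-fusion hydrogens, whereas a methyl nucleophile entering from the open convex face gives the opposite epimer. The only stereocenter of A1 is a carbon that ends as sp2 in the target, so it must induce C4 and C5 across the ring and is then lost. Rings A and B, with the quaternary carbon, are not addressed at all. The chosen strategy spends more steps on rings C and D but takes C8 from the chiral pool and sets C10 by a stereospecific shift.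

Alternative 2: Rings A and B are cut at O–C18, C13–C14 and O–C22. Forward, a silyl triflate with a hindered base activates the terminal epoxide of diepoxy acid A3; the inner epoxide oxygen closes ring A, the alkene opens the epoxonium ion at C14 to close ring B, and the carboxyl captures the cation to give hydroxy lactone A4. In its favour: this is the most step-economic proposal. A4 is the desilylated form of 15, which the chosen route reaches only after ten steps, and two rings, three bonds and three stereocenters are set at once; on bonds per step it is stronger. Against it for this target: an ionic opening is anti, so the cis A/B fusion requires the inner epoxide to come from a (Z)-trisubstituted alkene, and the cis lactone requires a (Z)-alkene as well. A3 is therefore the less accessible (Z,Z) isomer, with two epoxides to be set enantioselectively on alkenes that are not allylic alcohols. The cascade also has several exits (exo opening of the epoxonium ion, direct attack of the carboxyl on an epoxide, proton loss from the tertiary cation), and (Z)-alkenes cyclize through chairs with an axial substituent. In the chosen strategy the radical does not depend on epoxide geometry, C19 comes from a Sharpless epoxidation of an allylic alcohol and C22 from linalool, and each ring closure can be checked on its own.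

Alternative 3: Ring D is cut at C5–C6. Forward, a Lewis acid promotes conrotatory Nazarov closure of the silylvinyl ketone A5, and loss of the silyl group leaves the cis-fused cyclopentenone A6 with its alkene away from the ring fusion. In its favour: silicon-directed Nazarov reactions place the alkene reliably, and A6 already holds C10 with its two-carbon arm and the C1=C2 alkene. On this point it is stronger than the chosen route, which needs steps 24 to 27 for the same result. Against it: A5 contains a skipped diene in a seven-membered ring, which a Lewis acid can move into conjugation with the dienone. The face of closure at C5 is controlled only by the remote C10 through the CMe2 carbon, and the cis fusion depends on a kinetic protonation. A6 still needs conjugate reduction and the same methyl carbinol as in Alternative 1, with the same facial problem. The union with ring B would then have to form C11–C13 at a carbon flanked by two fully substituted carbons, or ring B would have to be built on the arm. The chosen strategy puts its one uncertain event on ring B and joins the halves at a carbonyl group.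

Key step: step 5

Remark: building blocks that bring two or more carbon atoms into the skeleton are numbered as starting materials; smaller reagents stand under "Reagents that add atoms".
Remark: step 9 gives both C17 epimers; compounds 14 to 19 and 37 to 44 are carried as C17 epimer pairs, which converge in step 29 where C17 becomes the ketone carbon, and their SMILES leave C17 undefined (38 is also a C10 epimer pair, removed in step 25).
Assumption: (S)-linalool 20 of high enantiomeric purity is used; both enantiomers of linalool are articles of commerce.

## Route

Step 1
Reactants: 1 (R)-linalool; 2 acryloyl chloride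
Product: 3 (R)-linalyl acrylate
Conditions: n-BuLi, THF, −78 °C; then 2, −78 → 0 °C
Reagents that add atoms: none
Why: O-acylation of the lithium alkoxide of a tertiary alcohol by an acyl chloride; the low temperature limits polymerization of the acrylate, and the carbinol carbon is not touched.

Step 2
Reactants: 3 (R)-linalyl acrylate
Product: 4 (E)-8-hydroxylinalyl acrylate
Conditions: SeO2 (0.5 equiv), t-BuOOH, CH2Cl2, 0 → 25 °C
Reagents that add atoms: selenium dioxide O=[Se]=O (delivers the oxygen atom); tert-butyl hydroperoxide CC(C)(C)OO (reoxidizes it)
Why: Allylic oxidation with SeO2 (ene reaction, then 2,3-shift) takes the (E)-methyl group of a trisubstituted alkene and keeps the E geometry; the vinyl group has no allylic hydrogen and the acrylate is electron-poor.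

Step 3
Reactants: 4 (E)-8-hydroxylinalyl acrylate
Product: 5 epoxy alcohol acrylate
Conditions: Ti(OiPr)4, D-(−)-diisopropyl tartrate, t-BuOOH, 4 Å sieves, CH2Cl2, −20 °C
Reagents that add atoms: tert-butyl hydroperoxide CC(C)(C)OO
Why: Sharpless asymmetric epoxidation acts only on the allylic alcohol; the D-(−)-tartrate should give the (2R,3R)-epoxide of an (E)-2-methylalk-2-en-1-ol, which sets C19. The tertiary oxygen is an ester, so it cannot open the epoxide to a tetrahydrofuran.

Step 4
Reactants: 5 epoxy alcohol acrylate
Product: 6 epoxy alcohol butenolide
Conditions: second-generation Grubbs catalyst (5 mol %), CH2Cl2, 40 °C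
Reagents that add atoms: none
Why: Ring-closing metathesis of an acrylate with the neighbouring vinyl group gives the 5,5-disubstituted butenolide; the former trisubstituted alkene is already an epoxide, so no other ring closure is open.

Step 5
Reactants: 6 epoxy alcohol butenolide
Product: 8 ring B diol lactone, via tertiary titanoxy radical 7 (not isolated)
Conditions: Cp2TiCl2 (3 equiv), Zn dust, THF, 25 °C, slow addition of 6; aq. NaH2PO4
Reagents that add atoms: none
Why: Cp2TiCl (trivalent titanium), made from Cp2TiCl2 and Zn, transfers one electron to the epoxide, which opens at its fully substituted carbon to the tertiary C14 radical 7 while the oxygen stays on C19 as an alkoxide of tetravalent titanium; the nucleophilic radical adds to the β-carbon C13 of the butenolide, and the α-lactone radical is reduced by a second Cp2TiCl to a titanium enolate that is protonated on work-up. This is the known reductive epoxide opening by trivalent titanium followed by radical cyclization onto an α,β-unsaturated ester (here a lactone), and 2,3-epoxy alcohols with a free hydroxyl are known to open in the same sense. Ring B closes in the 6-exo-trig mode, and C13–C14 is the only new skeletal bond. C13 is fixed by the lactone: the four-atom tether starts at C22 of the planar butenolide and can reach C13 only on the face on which it stands, so the lactone stays cis-fused and the C13 side chain is cis to the C22 oxygen. C14 comes from a planar radical and is decided only in the ring closure: attack perpendicular to the butenolide allows a single chair, with the lactone oxygen and the C19 titanoxy group axial, and in that chair the free hydroxymethyl oxygen can bind the titanium on the C19 oxygen (six-membered chelate) only from the pseudo-equatorial site, which puts C15 cis to that oxygen and the methyl group axial, as in the target. The step needs face selectivity at C14 and ring closure faster than reduction or hydrogen loss of the radical; the first rests on the chelate and the lactone tether, the second on the slow capture of tertiary radicals by the bulky titanium reagent and on slow addition of 6.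

Step 6
Reactants: 8 ring B diol lactone
Product: 9 ring B hydroxy aldehyde lactone
Conditions: TEMPO (cat.), PhI(OAc)2, CH2Cl2, 25 °C
Reagents that add atoms: none
Why: Oxoammonium oxidation (TEMPO with a hypervalent iodine co-oxidant) takes the primary alcohol and leaves the hindered secondary C19 hydroxyl; the aldehyde has no α-hydrogen, so C14 is safe.

Step 7
Reactants: 9 ring B hydroxy aldehyde lactone
Product: 10 ring B vinyl hydroxy lactone
Conditions: Zn, CH2Br2, TiCl4, THF, 0 → 25 °C
Reagents that add atoms: dibromomethane BrCBr
Why: Takai–Lombardo methylenation is not basic, so the β-hydroxy aldehyde cannot undergo retro-aldol cleavage as it might with a phosphorus ylide, and the reagent does not attack the lactone.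

Step 8
Reactants: 10 ring B vinyl hydroxy lactone; 11 1-bromo-2-methylprop-1-ene
Product: 13 ring B homoprenyl hydroxy lactone, via B-alkyl-9-BBN adduct 12 (not isolated)
Conditions: 9-BBN (2.2 equiv), THF, 0 → 25 °C; then 11, Pd(dppf)Cl2 (cat.), AsPh3, K3PO4, DMF/H2O, 50 °C
Reagents that add atoms: none
Why: Hydroboration puts boron on the terminal carbon (the hydroxyl first takes one equivalent as a borinate), and the B-alkyl Suzuki–Miyaura coupling with 11 forms C16–C17; no stereocenter is made and 9-BBN leaves the lactone alone.

Step 9
Reactants: 13 ring B homoprenyl hydroxy lactone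
Product: 14 epoxy hydroxy lactone (C17 epimers)
Conditions: mCPBA, NaHCO3, CH2Cl2, 0 °C
Reagents that add atoms: 3-chloroperbenzoic acid OOC(=O)c1cccc(Cl)c1
Why: Peracid epoxidation of the only alkene; the buffer keeps acid from opening the epoxide early, and both C17 epimers are acceptable because C17 becomes the ketone.

Step 10
Reactants: 14 epoxy hydroxy lactone (C17 epimers)
Product: 15 ring A/B oxepane lactone triisopropylsilyl ether
Conditions: iPr3SiOTf, 2,6-lutidine, MeNO2, −20 → 0 °C
Reagents that add atoms: triisopropylsilyl trifluoromethanesulfonate CC(C)[Si](OS(=O)(=O)C(F)(F)F)(C(C)C)C(C)C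
Why: The silyl triflate silylates the epoxide oxygen, the bond to the gem-dimethyl carbon C18 loosens, and the axial C19 hydroxyl attacks C18 in a 7-endo opening; this is the known silyl triflate promoted endo cyclization of hydroxy epoxides with a fully substituted distal carbon. The silyl group stays on the C17 oxygen and C19 keeps its configuration, so ring A is cis-fused.

Step 11
Reactants: 15 ring A/B oxepane lactone triisopropylsilyl ether
Product: 16 ring A/B diol
Conditions: LiAlH4, THF, 0 °C
Reagents that add atoms: none
Why: Hydride reduction of the lactone gives the primary C12 alcohol and frees the tertiary C22 hydroxyl; the silyl ether and the oxepane are inert.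

Step 12
Reactants: 16 ring A/B diol
Product: 17 bis(triethylsilyl) ether
Conditions: Et3SiOTf (2.5 equiv), 2,6-lutidine, CH2Cl2, −78 → 0 °C
Reagents that add atoms: triethylsilyl trifluoromethanesulfonate CC[Si](CC)(CC)OS(=O)(=O)C(F)(F)F
Why: The silyl triflate silylates both hydroxyls, including the tertiary one; the tertiary oxygen must be capped before C12 becomes a leaving group, or a tetrahydrofuran would form.

Step 13
Reactants: 17 bis(triethylsilyl) ether
Product: 18 primary alcohol
Conditions: pyridinium p-toluenesulfonate (cat.), MeOH/CH2Cl2, 0 °C
Reagents that add atoms: none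
Why: Mild acid methanolysis removes a primary triethylsilyl ether much faster than the tertiary triethylsilyl or the secondary triisopropylsilyl ether.

Step 14
Reactants: 18 primary alcohol
Product: 19 ring A/B iodide
Conditions: I2, PPh3, imidazole, CH2Cl2, 0 → 25 °C
Reagents that add atoms: iodine II
Why: Appel-type iodination of an unhindered primary alcohol through its alkoxyphosphonium salt; no free hydroxyl is left to compete.

Step 15
Reactants: 20 (S)-linalool
Product: 21 (S)-1-methylcyclopent-2-en-1-ol
Conditions: second-generation Grubbs catalyst (0.5 mol %), neat, 25 °C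
Reagents that add atoms: none
Why: Ring-closing metathesis between the vinyl group and the trisubstituted alkene of linalool closes the cyclopentene and expels 2-methylpropene; the carbinol carbon (later C8) is untouched and keeps its configuration.

Step 16
Reactants: 21 (S)-1-methylcyclopent-2-en-1-ol
Product: 22 cis-epoxy alcohol
Conditions: mCPBA, NaHCO3, CH2Cl2, 0 °C
Reagents that add atoms: 3-chloroperbenzoic acid OOC(=O)c1cccc(Cl)c1
Why: Hydroxyl-directed peracid epoxidation of a cyclic allylic alcohol delivers oxygen to the face of the hydroxyl, which is also the face away from the methyl group.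

Step 17
Reactants: 22 cis-epoxy alcohol; 23 isobutyronitrile
Product: 25 nitrile diol, via lithiated isobutyronitrile 24 (not isolated)
Conditions: 23, LiN(iPr)2 (2.2 equiv), THF, −78 °C; then 22, 25 → 60 °C; H2O
Reagents that add atoms: none
Why: Epoxide opening by a nitrile-stabilized tertiary carbanion, at the epoxide carbon remote from the fully substituted alkoxide carbon and with inversion; this sets C5 with the CMe2 group trans to both oxygens. The alkoxide is cis to the epoxide and cannot trigger an epoxide migration.

Step 18
Reactants: 25 nitrile diol
Product: 26 nitrile ketol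
Conditions: (COCl)2, DMSO, CH2Cl2, −78 °C; then iPr2NEt, −78 → −20 °C
Reagents that add atoms: none
Why: Swern oxidation takes only the secondary alcohol and does not cleave the 1,2-diol; the cold hindered base leaves the α-stereocenter C5 in place.

Step 19
Reactants: 26 nitrile ketol
Product: 27 silyloxy ketone nitrile
Conditions: Et3SiOTf, 2,6-lutidine, CH2Cl2, −78 → 0 °C
Reagents that add atoms: triethylsilyl trifluoromethanesulfonate CC[Si](CC)(CC)OS(=O)(=O)C(F)(F)F
Why: Silylation of the tertiary hydroxyl, which is faster than enol silane formation at low temperature; the ether protects C8–O through the organolithium steps.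

Step 20
Reactants: 27 silyloxy ketone nitrile
Product: 28 methylidene nitrile
Conditions: Zn, CH2Br2, TiCl4, THF/CH2Cl2, 0 → 25 °C
Reagents that add atoms: dibromomethane BrCBr
Why: Takai–Lombardo methylenation works on hindered, enolizable ketones without base, so the epimerizable C5 is kept, and it tolerates the nitrile.

Step 21
Reactants: 28 methylidene nitrile; 29 bromoethene
Product: 31 allyl nitrile, via alkylborane 30 (not isolated)
Conditions: 9-BBN, THF, 25 → 60 °C; then 29, Pd(dppf)Cl2 (cat.), K3PO4, THF/DMF/H2O, 25 → 50 °C
Reagents that add atoms: none
Why: Hydroboration of the exocyclic alkene; the lower face is blocked by the C8 methyl and the CMe2 group on C5, so hydrogen should add to C4 from the face of H5, which gives the cis ring fusion. B-alkyl Suzuki–Miyaura coupling with 29 then completes the allyl group (C3, C2).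

Step 22
Reactants: 31 allyl nitrile; 32 2-bromopropene
Product: 35 dienone, via isopropenyllithium 33 (not isolated), via N-lithio ketimine 34 (not isolated)
Conditions: 32, t-BuLi (2 equiv), Et2O, −78 °C; then 31, −78 → 0 °C; aq. AcOH, 25 °C
Reagents that add atoms: water O
Why: Addition of an alkenyllithium to a nitrile stops at the N-lithio ketimine, and mild acid hydrolysis gives the isopropenyl ketone (C10, C1 and its methyl); the silyl ether and the terminal alkene are inert.

Step 23
Reactants: 35 dienone
Product: 36 ring C/D enone
Conditions: second-generation Grubbs catalyst (10 mol %), toluene, 80 °C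
Reagents that add atoms: none
Why: Ring-closing metathesis of the allyl group with the 1,1-disubstituted enone alkene closes the seven-membered ring as a 2-methylcycloheptenone, helped by the gem-dimethyl group and the cis arrangement of the two arms.

Step 24
Reactants: 19 ring A/B iodide; 36 ring C/D enone
Product: 38 tertiary allylic alcohol, via primary alkyllithium 37 (not isolated)
Conditions: 19, t-BuLi (2.1 equiv), Et2O/pentane, −78 °C; then 36, THF, −78 → −20 °C; H2O
Reagents that add atoms: none
Why: Iodine–lithium exchange gives the primary alkyllithium, which adds 1,2 to the enone carbonyl as alkyllithiums do with 2,6,6-trisubstituted cyclohexenones; the ketone has no α′-hydrogen. The new center at C10 is removed in step 25.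

Step 25
Reactants: 38 tertiary allylic alcohol
Product: 39 transposed enone
Conditions: pyridinium chlorochromate [C5H5NH][CrO3Cl], 4 Å sieves, CH2Cl2, 25 °C
Reagents that add atoms: pyridinium chlorochromate [O-][Cr](=O)(=O)Cl.c1cc[nH+]cc1
Why: Babler–Dauben oxidation: the chromate ester of the tertiary allylic alcohol shifts 1,3 and is oxidized, giving the enone with the carbonyl at C2 and the alkene at C1=C10; the silyl ethers survive the brief mildly acidic conditions.

Step 26
Reactants: 39 transposed enone
Product: 40 allylic alcohol
Conditions: (S)-2-methyl-CBS-oxazaborolidine (0.5 equiv), BH3·SMe2, THF, −20 °C; MeOH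
Reagents that add atoms: none
Why: Corey–Bakshi–Shibata reduction with the α-methyl alkenyl side as the large group should give the (R)-carbinol at C2 (priorities O > C1 > C3 > H), with the hydroxyl on the face opposite to H4 and H5; this face is chosen by the catalyst, not by the substrate.

Step 27
Reactants: 40 allylic alcohol
Product: 43 tris-silyl ether of the triol, via sulfonylhydrazine 41 (not isolated), via allylic diazene 42 (not isolated)
Conditions: 2-nitrobenzenesulfonylhydrazide, PPh3, diethyl azodicarboxylate, THF, −30 → 25 °C
Reagents that add atoms: none
Why: Myers reductive allylic transposition: Mitsunobu displacement inverts C2, loss of sulfinic acid gives the allylic diazene, and its retro-ene loss of N2 delivers hydrogen to C10 on the face of the C2–N bond while the alkene moves to C1=C2. With the carbinol of 40 this places H10 on the face of H4 and H5 and the linker on the other, as in the target.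

Step 28
Reactants: 43 tris-silyl ether of the triol
Product: 44 triol
Conditions: Bu4NF, THF, 50 °C
Reagents that add atoms: none
Why: Fluoride cleaves the two tertiary triethylsilyl ethers and the hindered triisopropylsilyl ether without acid, so neither tertiary alcohol can eliminate and the alkene cannot move.

Step 29
Reactants: 44 triol
Product: 45 target
Conditions: Dess–Martin periodinane, NaHCO3, CH2Cl2, 25 °C
Reagents that add atoms: none
Why: Dess–Martin oxidation can act only on the one secondary alcohol (C17); both C17 epimers give the same ketone, and the tertiary alcohols and the alkene are inert.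

## Compound list

1 | (R)-linalool, (3R)-3,7-dimethylocta-1,6-dien-3-ol | CC(C)=CCC[C@@](C)(O)C=C | starting material
2 | acryloyl chloride (prop-2-enoyl chloride) | C=CC(=O)Cl | starting material
3 | (R)-linalyl acrylate, (3R)-3,7-dimethylocta-1,6-dien-3-yl prop-2-enoate | C=CC(=O)O[C@@](C)(C=C)CCC=C(C)C | intermediate
4 | (3R,6E)-8-hydroxy-3,7-dimethylocta-1,6-dien-3-yl prop-2-enoate | C=CC(=O)O[C@@](C)(C=C)CC/C=C(\C)CO | intermediate
5 | (3R)-5-[(2R,3R)-3-(hydroxymethyl)-3-methyloxiran-2-yl]-3-methylpent-1-en-3-yl prop-2-enoate | C=CC(=O)O[C@@](C)(C=C)CC[C@H]1O[C@]1(C)CO | intermediate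
6 | (5R)-5-{2-[(2R,3R)-3-(hydroxymethyl)-3-methyloxiran-2-yl]ethyl}-5-methylfuran-2(5H)-one (key-step precursor) | O=C1C=C[C@@](C)(CC[C@H]2O[C@]2(C)CO)O1 | intermediate
7 | ring-opened 6: tertiary C14 radical with the Cp2ClTi–O group on C19 | O=C1C=C[C@@](C)(CC[C@@H](O[Ti](Cl)(C2C=CC=C2)C2C=CC=C2)[C](C)CO)O1 | intermediate (not isolated)
8 | (3aS,4R,5R,7aR)-5-hydroxy-4-(hydroxymethyl)-4,7a-dimethylhexahydro-1-benzofuran-2(3H)-one (key-step product; cis-fused lactone, C14 methyl on the face of the C13 side chain, C19 hydroxyl and hydroxymethyl on the other) | O=C1C[C@H]2[C@](C)(CO)[C@H](O)CC[C@@]2(C)O1 | intermediate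
9 | 8 with the hydroxymethyl group oxidized to the aldehyde, stereocenters as in 8 | O=C1C[C@H]2[C@](C)(C=O)[C@H](O)CC[C@@]2(C)O1 | intermediate
10 | 8 with a vinyl group in place of hydroxymethyl | O=C1C[C@H]2[C@](C)(C=C)[C@H](O)CC[C@@]2(C)O1 | intermediate
11 | 1-bromo-2-methylprop-1-ene | CC(C)=CBr | starting material
12 | 10 hydroborated at the terminal carbon, hydroxyl as 9-BBN borinate | O=C1C[C@H]2[C@](C)(CCB3C4CCCC3CCC4)[C@H](OB3C4CCCC3CCC4)CC[C@@]2(C)O1 | intermediate (not isolated)
13 | 8 with a 4-methylpent-3-enyl group in place of hydroxymethyl | O=C1C[C@H]2[C@](C)(CCC=C(C)C)[C@H](O)CC[C@@]2(C)O1 | intermediate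
14 | 13 epoxidized at the trisubstituted alkene, both C17 epimers | O=C1C[C@H]2[C@](C)(CCC3OC3(C)C)[C@H](O)CC[C@@]2(C)O1 | intermediate
15 | tricyclic lactone with cis-fused 2,2-dimethyloxepane (ring A) on ring B, C17–O-triisopropylsilyl, C17 epimers | O=C1C[C@H]2[C@]3(C)CCC(O[Si](C(C)C)(C(C)C)C(C)C)C(C)(C)O[C@@H]3CC[C@@]2(C)O1 | intermediate
16 | ring A/B diol: 15 with the lactone reduced to the 2-hydroxyethyl arm on C13 and free C22 hydroxyl | OCC[C@H]1[C@]2(C)CCC(O[Si](C(C)C)(C(C)C)C(C)C)C(C)(C)O[C@@H]2CC[C@@]1(C)O | intermediate
17 | bis(triethylsilyl) ether of 16 | CC[Si](CC)(CC)OCC[C@H]1[C@]2(C)CCC(O[Si](C(C)C)(C(C)C)C(C)C)C(C)(C)O[C@@H]2CC[C@@]1(C)O[Si](CC)(CC)CC | intermediate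
18 | 17 with the primary hydroxyl free | OCC[C@H]1[C@]2(C)CCC(O[Si](C(C)C)(C(C)C)C(C)C)C(C)(C)O[C@@H]2CC[C@@]1(C)O[Si](CC)(CC)CC | intermediate
19 | ring A/B iodide: 18 with iodine in place of the primary hydroxyl | ICC[C@H]1[C@]2(C)CCC(O[Si](C(C)C)(C(C)C)C(C)C)C(C)(C)O[C@@H]2CC[C@@]1(C)O[Si](CC)(CC)CC | intermediate
20 | (S)-linalool, (3S)-3,7-dimethylocta-1,6-dien-3-ol | CC(C)=CCC[C@](C)(O)C=C | starting material
21 | (1S)-1-methylcyclopent-2-en-1-ol | C[C@@]1(O)C=CCC1 | intermediate
22 | (1R,2S,5R)-2-methyl-6-oxabicyclo[3.1.0]hexan-2-ol (epoxide cis to hydroxyl) | C[C@@]1(O)[C@@H]2O[C@@H]2CC1 | intermediate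
23 | isobutyronitrile (2-methylpropanenitrile) | CC(C)C#N | starting material
24 | 2-lithio-2-methylpropanenitrile | [Li]C(C)(C)C#N | intermediate (not isolated)
25 | 2-[(1R,2R,3S)-2,3-dihydroxy-3-methylcyclopentyl]-2-methylpropanenitrile | C[C@@]1(O)[C@H](O)[C@@H](C(C)(C)C#N)CC1 | intermediate
26 | 2-[(1R,3S)-3-hydroxy-3-methyl-2-oxocyclopentyl]-2-methylpropanenitrile | C[C@@]1(O)C(=O)[C@@H](C(C)(C)C#N)CC1 | intermediate
27 | triethylsilyl ether of 26 | C[C@@]1(O[Si](CC)(CC)CC)C(=O)[C@@H](C(C)(C)C#N)CC1 | intermediate
28 | 27 with the ketone replaced by an exocyclic methylidene group | C[C@@]1(O[Si](CC)(CC)CC)C(=C)[C@@H](C(C)(C)C#N)CC1 | intermediate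
29 | bromoethene (vinyl bromide) | C=CBr | starting material
30 | 28 hydroborated: (9-BBN)methyl group on C4, H4 cis to H5 | C[C@@]1(O[Si](CC)(CC)CC)[C@@H](CB2C3CCCC2CCC3)[C@@H](C(C)(C)C#N)CC1 | intermediate (not isolated)
31 | cyclopentane with cis allyl (C4) and 2-cyanopropan-2-yl (C5) groups, both trans to the C8 silyloxy group | C[C@@]1(O[Si](CC)(CC)CC)[C@@H](CC=C)[C@@H](C(C)(C)C#N)CC1 | intermediate
32 | 2-bromopropene | CC(Br)=C | starting material
33 | isopropenyllithium | [Li]C(C)=C | intermediate (not isolated)
34 | N-lithio ketimine from 31 and 33 | C[C@@]1(O[Si](CC)(CC)CC)[C@@H](CC=C)[C@@H](C(C)(C)C(=N[Li])C(C)=C)CC1 | intermediate (not isolated)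
35 | 31 with the nitrile converted to the isopropenyl ketone | C[C@@]1(O[Si](CC)(CC)CC)[C@@H](CC=C)[C@@H](C(C)(C)C(=O)C(C)=C)CC1 | intermediate
36 | cis-fused hydroazulenone: C10 ketone, C1(methyl)=C2 alkene, C9 gem-dimethyl, C8 methyl and triethylsilyloxy (oxygen cis to H4 and H5) | C[C@@]1(O[Si](CC)(CC)CC)[C@H]2CC=C(C)C(=O)C(C)(C)[C@H]2CC1 | intermediate
37 | primary alkyllithium from 19 | [Li]CC[C@H]1[C@]2(C)CCC(O[Si](C(C)C)(C(C)C)C(C)C)C(C)(C)O[C@@H]2CC[C@@]1(C)O[Si](CC)(CC)CC | intermediate (not isolated)
38 | adduct of 37 at the carbonyl of 36: tertiary allylic alcohol at C10 (C10 epimers) | C[C@@]1(O[Si](CC)(CC)CC)[C@H]2CC=C(C)C(O)(CC[C@H]3[C@]4(C)CCC(O[Si](C(C)C)(C(C)C)C(C)C)C(C)(C)O[C@@H]4CC[C@@]3(C)O[Si](CC)(CC)CC)C(C)(C)[C@H]2CC1 | intermediate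
39 | transposed enone: C2 ketone, C1(methyl)=C10 alkene carrying the linker | C[C@@]1(O[Si](CC)(CC)CC)[C@H]2CC(=O)C(C)=C(CC[C@H]3[C@]4(C)CCC(O[Si](C(C)C)(C(C)C)C(C)C)C(C)(C)O[C@@H]4CC[C@@]3(C)O[Si](CC)(CC)CC)C(C)(C)[C@H]2CC1 | intermediate
40 | allylic alcohol from 39: (R)-carbinol at C2, hydroxyl trans to H4 and H5 | C[C@@]1(O[Si](CC)(CC)CC)[C@H]2C[C@@H](O)C(C)=C(CC[C@H]3[C@]4(C)CCC(O[Si](C(C)C)(C(C)C)C(C)C)C(C)(C)O[C@@H]4CC[C@@]3(C)O[Si](CC)(CC)CC)C(C)(C)[C@H]2CC1 | intermediate
41 | N-alkyl-N-(2-nitrobenzenesulfonyl)hydrazine at C2, inverted | C[C@@]1(O[Si](CC)(CC)CC)[C@H]2C[C@H](N(N)S(=O)(=O)c5ccccc5[N+](=O)[O-])C(C)=C(CC[C@H]3[C@]4(C)CCC(O[Si](C(C)C)(C(C)C)C(C)C)C(C)(C)O[C@@H]4CC[C@@]3(C)O[Si](CC)(CC)CC)C(C)(C)[C@H]2CC1 | intermediate (not isolated)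
42 | allylic diazene at C2 | C[C@@]1(O[Si](CC)(CC)CC)[C@H]2C[C@H](N=N)C(C)=C(CC[C@H]3[C@]4(C)CCC(O[Si](C(C)C)(C(C)C)C(C)C)C(C)(C)O[C@@H]4CC[C@@]3(C)O[Si](CC)(CC)CC)C(C)(C)[C@H]2CC1 | intermediate (not isolated)
43 | full skeleton with C1=C2 alkene and C10–H; C8–O and C22–O triethylsilyl, C17–O triisopropylsilyl | C[C@@]1(O[Si](CC)(CC)CC)[C@H]2CC=C(C)[C@@H](CC[C@H]3[C@]4(C)CCC(O[Si](C(C)C)(C(C)C)C(C)C)C(C)(C)O[C@@H]4CC[C@@]3(C)O[Si](CC)(CC)CC)C(C)(C)[C@H]2CC1 | intermediate
44 | triol: target with C17 hydroxyl in place of the ketone (C17 epimers) | C[C@@]1(O)[C@H]2CC=C(C)[C@@H](CC[C@H]3[C@]4(C)CCC(O)C(C)(C)O[C@@H]4CC[C@@]3(C)O)C(C)(C)[C@H]2CC1 | intermediate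
45 | CNP0194989.5 | C[C@@]1(O)[C@H]2CC=C(C)[C@@H](CC[C@H]3[C@]4(C)CCC(=O)C(C)(C)O[C@@H]4CC[C@@]3(C)O)C(C)(C)[C@H]2CC1 | target

## Step count and least certain steps

Total step count: 29. Longest linear sequence: 20 steps (1 to 14, then 24 to 29); the ring C/D branch (15 to 23) has 9 steps.

Step 5 (key step). The most likely failure is poor facial selectivity at the planar C14 radical. If the ring closes through a boat-like arrangement, or if the hydroxymethyl oxygen does not bind the titanium, C15 ends trans to the C19 oxygen. The second risk is loss of the tertiary radical by reduction or hydrogen loss before it reaches the butenolide. The fallback sets out from 6 and returns at 8, and makes the same radical inside a ring that ties C15 to the C19 oxygen. Me3SiOTf with an amidine base isomerizes the epoxide of 6 to the allylic silyl ether with an exocyclic methylene group, the bis(trimethylsilyl) ether F1. Mild acid methanolysis gives the methylene diol F2, and 2,2-dimethoxypropane with an acid catalyst gives the 5-methylene-1,3-dioxane F3. Hydrogen-atom transfer from an iron hydride (Fe(acac)3, PhSiH3, EtOH) to the methylene group creates the tertiary radical on the dioxane ring, and 6-exo addition to the butenolide gives the tricyclic acetonide F4. The acetal can bridge C19–O and C15 only when they are gauche, which in the lactone-enforced chair is the cis arrangement. Aqueous acetic acid then frees 8.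

Step 10. The likely failure is opening of the epoxide in the 6-exo mode at C17 (a tetrahydropyran with a hydroxy-isopropyl group), because the exo path is entropically easier; the C19 hydroxyl may also be silylated before it attacks. The fallback sets out from 13 and returns at 15, and uses an alkene activation that is strictly Markovnikov. Hg(OCOCF3)2 adds the C19 hydroxyl to C18 of the trisubstituted alkene; after chloride exchange this is the chloromercurio oxepane F5. NaBH4 under O2 in DMF replaces mercury by hydroxyl to give the oxepanol F6, and iPr3SiOTf with 2,6-lutidine gives 15.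

Step 24. The likely failure is incomplete addition to the hindered carbonyl, with deprotonation of 36 at C3 (dienolate formation) or coupling of the alkyllithium with unreacted iodide. The fallback sets out from 36 and 19, returns at 43 and bypasses steps 25 to 27. KN(SiMe3)2 and PhNTf2 convert 36 through its dienolate into the dienyl triflate F7. Iodide 19 with t-BuLi and then B-methoxy-9-BBN gives the lithium borate F8. Pd(dppf)Cl2 couples F7 and F8 to the ring C diene F9 (C10=C1 and C2=C3). 1,4-Hydrogenation with (naphthalene)Cr(CO)3 and H2 adds hydrogen to C10 and C3 from the open face of the cisoid diene and leaves the C1=C2 alkene, giving 43.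

Step 27 (with step 26). The likely failures are a mismatch between catalyst and substrate in step 26, which would give the C2 epimer and then the wrong face at C10, and a sluggish Mitsunobu displacement at the hindered allylic carbinol. The fallback sets out from 39 and returns at 43. Tosylhydrazide converts 39 into the tosylhydrazone F10. Catecholborane then adds hydride to the C=N carbon, and NaOAc with heat expels sulfinate to give the same kind of allylic diazene, which loses N2 with hydrogen transfer to C10. Here the nitrogen ends opposite to the entering hydride, so this sequence needs hydride on the face opposite to the one needed in step 26. A substrate bias that defeats the catalyst in step 26 therefore works in favour of the fallback.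

## Further compounds

F1 | step 5 | bis(trimethylsilyl) ether of the methylene diol (butenolide with C19–OSiMe3, exocyclic C14=CH2, CH2OSiMe3) | O=C1C=C[C@@](C)(CC[C@@H](O[Si](C)(C)C)C(=C)CO[Si](C)(C)C)O1
F2 | step 5 | methylene diol (butenolide with C19–OH, exocyclic C14=CH2, CH2OH) | O=C1C=C[C@@](C)(CC[C@@H](O)C(=C)CO)O1
F3 | step 5 | 5-methylene-1,3-dioxane (acetonide of F2) | O=C1C=C[C@@](C)(CC[C@H]2OC(C)(C)OCC2=C)O1
F4 | step 5 | tricyclic acetonide of 8 | O=C1C[C@H]2[C@]3(C)COC(C)(C)O[C@@H]3CC[C@@]2(C)O1
F5 | step 10 | chloromercurio oxepane lactone (HgCl on C17) | O=C1C[C@H]2[C@]3(C)CCC([Hg]Cl)C(C)(C)O[C@@H]3CC[C@@]2(C)O1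
F6 | step 10 | oxepanol lactone (C17–OH) | O=C1C[C@H]2[C@]3(C)CCC(O)C(C)(C)O[C@@H]3CC[C@@]2(C)O1
F7 | step 24 | dienyl triflate of 36 (C10–OTf, C10=C1, C2=C3) | C[C@@]1(O[Si](CC)(CC)CC)[C@H]2C=CC(C)=C(OS(=O)(=O)C(F)(F)F)C(C)(C)[C@H]2CC1
F8 | step 24 | lithium B-alkyl-B-methoxy-9-BBN borate from 19 | CO[B-]1(CC[C@H]4[C@]5(C)CCC(O[Si](C(C)C)(C(C)C)C(C)C)C(C)(C)O[C@@H]5CC[C@@]4(C)O[Si](CC)(CC)CC)C2CCCC1CCC2.[Li+]
F9 | step 24 | ring C diene carrying the linker on C10 | C[C@@]1(O[Si](CC)(CC)CC)[C@H]2C=CC(C)=C(CC[C@H]3[C@]4(C)CCC(O[Si](C(C)C)(C(C)C)C(C)C)C(C)(C)O[C@@H]4CC[C@@]3(C)O[Si](CC)(CC)CC)C(C)(C)[C@H]2CC1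
F10 | step 27 | tosylhydrazone of 39 | C[C@@]1(O[Si](CC)(CC)CC)[C@H]2CC(=NNS(=O)(=O)c5ccc(C)cc5)C(C)=C(CC[C@H]3[C@]4(C)CCC(O[Si](C(C)C)(C(C)C)C(C)C)C(C)(C)O[C@@H]4CC[C@@]3(C)O[Si](CC)(CC)CC)C(C)(C)[C@H]2CC1
A1 | alternative 1 | 5-methyl-2-(5-methylhex-4-enoyl)cyclopent-1-enyl acetate | CC(=O)OC1=C(C(=O)CCC=C(C)C)CC[C@@H]1C
A2 | alternative 1 | cis-fused ring C/D diketone (ketones at C10 and C8) | C[C@@H]1CC[C@H]2[C@H](CCC2=O)C(C)(C)C1=O
A3 | alternative 2 | (Z)-diepoxy acid (inner and terminal epoxides of a homofarnesic acid) | OC(=O)C/C=C(/C)CC[C@H]1O[C@@]1(C)CC[C@H]1OC1(C)C
A4 | alternative 2 | tricyclic hydroxy lactone with rings A and B | O=C1C[C@H]2[C@]3(C)CC[C@@H](O)C(C)(C)O[C@@H]3CC[C@@]2(C)O1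
A5 | alternative 3 | cycloheptadienyl (E)-2-(trimethylsilyl)vinyl ketone | CC1=CCC(C(=O)/C=C/[Si](C)(C)C)=CC(C)(C)[C@@H]1CCO[Si](C)(C)C(C)(C)C
A6 | alternative 3 | cis-fused ring C/D cyclopentenone | CC1=CC[C@H]2[C@H](C=CC2=O)C(C)(C)[C@@H]1CCO[Si](C)(C)C(C)(C)C
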